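Amounts come first: how much product a charge of starting material has made by a given time.

| flask | starting material | product | time |
|---|---|---|---|
| teal | 120 mM |  |  |
| red | 240 mM |  |  |
| green | 120 mM | 36.0 mM |  |
| violet | 550 mM |  | 9.2 min |

| run | time / min | [product] / mM |
|---|---|---|
| teal run | 0.52 | 2.3 |
| teal run | 1.6 | 13.2 |
| teal run | 3.0 | 30.0 |
| teal run | 4.8 | 48.4 |
| teal run | 6.9 | 64.9 |
| teal run | 9.2 | 75.8 |
| red run | 0.52 | 3.4 |
| red run | 1.6 | 19.5 |
| red run | 3.0 | 45.5 |
| red run | 4.8 | 77.1 |
| red run | 6.9 | 106.8 |
| red run | 9.2 | 132.5 |
| green run | 0.52 | 38.7 |
| green run | 1.6 | 49.3 |
| green run | 3.0 | 65.9 |
| green run | 4.8 | 85.7 |
| green run | 6.9 | 100.5 |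
| green run | 9.2 | 111.9 |

(standard deviation of a reading: 0.4 mM)

- the exponent of [starting material] in the starting rate at the charge of the teal run (at the point where two percent of the starting material have become product) (one fixed amount of product, the same in the runs compared)
- product in the violet run at 9.2 min, as a share of the starting material charged

- Overall: starting material -> product.
- Constant volume, constant temperature.
- Bound and free are read together.
- An order is taken over about fifteen percent of the charge, up and down.

At 3.0 min the green flask has made 29.9 mM beyond its added 36.0 mM, and the teal flask has made 30.0 mM at that time. The curves are therefore read as functions of time and charge, with added product left aside. At 1.6 min, the red flask against the teal flask gives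

m = ln(red product / teal product) / ln(red charge / teal charge) = 0.563

This m, the charge exponent, the power of the charge that product follows at one time, is the first link. The next link is the lag (induction period) of the teal flask, read as the log-log slope of its first two readings:

s = 1.55

Taking m as the order is the weak link, since m compares equal times and the question compares equal amounts of product. So it is reforged. Early on, c(product) = A·t^s, with A growing as the charge to the power m. The rate s·c(product)/t at a fixed c(product) then grows as the s-th root of A, which gives

order = m/s = 0.362

For the violet flask, the exponent at 9.2 min gives the other end:

m(late) = 0.806

This is larger than the early m, and it compares the teal and red flasks when their product stands at 63.2% and 55.2% of their charges. Joining the ends by their mean, 0.684, and scaling up from the red flask gives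

c(product) = 234 mM, a share of 42.5%

The forecast gives 0.67 and 38.5%, holding that the doubled charge's weaker rise “indicates saturation”. The flask gives 0.36 for the order and 42.7% for the violet flask.

    starting material → intermediate (0.7200 min⁻¹)
    intermediate → product (1.248 min⁻¹)
    2 starting material ⇌ idle substrate dimer, settled at all times (105.0 L mol⁻¹)
    starting material → decomposed substrate (0.3282 min⁻¹)

The joining of two starting material to idle substrate dimer holds m below 1: taken away, the order at the teal charge goes from 0.36 to 0.60. With the joining taken away, each remaining step is first order in its one reactant, so m, read at 0.563 in the flasks as they are, becomes 1, and m/s, with s kept at its reading, becomes 0.645, beside the simulated 0.60. In the violet flask, product at 9.2 min stands at 42.7% of the charge as it is and at 68.7% with the same joining taken away, a difference of 26 percentage points.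

(The runs come from a simulation from invented constants; scatter was added.)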